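(The runs were computed for an exercise; scatter was added.)

Take cedar and alder and look for the crossing, the moment at which target stops being made faster than it is used up, which is the top of an intermediate's curve.

| flask | substrate | gas phase | remark | time |
|---|---|---|---|---|
| cedar | 19 mM | 1.1 mM (held) | run made earlier |  |
| alder | 42 mM | 1.1 mM (held) | run made earlier |  |
| flask | 28 mM | 1.1 mM (held) |  | 2.5 h |

| run | time / h | target / % |
|---|---|---|
| cedar | 0.333 | 36.6 |
| cedar | 0.500 | 50.2 |
| cedar | 0.833 | 64.2 |
| cedar | 1.33 | 64.3 |
| cedar | 2.50 | 43.7 |
| alder | 0.333 | 22.7 |
| alder | 0.500 | 33.0 |
| alder | 0.833 | 47.7 |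
| alder | 1.33 | 59.2 |
| alder | 2.50 | 48.4 |

(standard deviation of a reading: 0.3 percentage points)

- when, up to 2.5 h, the flask holds most target
- the amount of target, in percent of the substrate charged, at that time

I place the crossing where the slope of the readings changes sign, putting zero linearly between the midpoints of the last two intervals. That reads 1.09 h for cedar and 1.68 h for alder.

My doubt is that the last interval of alder is wide, 1.17 h, so its chord need not follow the curve near the top. I therefore apply the same rule to the three readings before the last one in each run. That reads 1.08 h for cedar, close to its first value, and 1.54 h for alder, earlier than its first value. The alder value is an extrapolation past the reading at 1.33 h, so it remains an estimate. I carry the charge exponent, the power of the substrate charge with which the crossing time grows, 0.442. Two runs cannot show that a power holds, but the flask lies between them, and from cedar I reckon its crossing at 1.29 h.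

The forecast gives 1.27 h and 64.5%, and says of itself: “This rests on estimated peak shapes, so the uncertainty is moderate.” My time stands later than its time.

The flask gives 1.25 h and 63.8%.

    substrate + dissolved gas ⇌ target (K = 14000 L mol⁻¹, k = 56.0 L mol⁻¹ min⁻¹)
    gas phase ⇌ dissolved gas, rate k2*(csat - [dissolved gas]) (kL = 0.640 min⁻¹)
    target ⇌ isomer of the product (K = 25.0, k = 0.00700 min⁻¹)

At 0.524 h the flask makes target 4.36 times as fast as it uses it up, each step taken net. At 2.50 h that ratio is 0.0944, and the crossing at 1.25 h lies between them, 0.0400 h before my reckoned time. Runs charged with 14.0 mM and 56.0 mM reach their times at 0.965 h and 1.80 h, a ratio of 1.87, and the exponent 0.442 gives 1.85 for that change of charge.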